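**Retrosynthetic overview**
1. Plakortolide H is cut at C10=C11 (Julia–Kocienski) into enal 16 and sulfone 22; 16 comes from allylic alcohol 15.
2. The γ-lactone of 15 is made last, by translactonisation of hydroxy macrolactone 14; this deletes a temporary 11-membered lactone that ties the C1 carboxyl to C10 of the side chain.
3. 14 comes from open-chain keto ester 13 in the key step: the alkene CH2 (C5) adds to the C4 ketone and the distal peroxide oxygen traps the C6 cation, so the temporary macrolactone and the 1,2-dioxane close together.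
4. Enabling feature: C4 (tertiary C–O) and C6 (tertiary C–O–O) are 1,3 across the C5 methylene with the peroxide already on C3 (a Prins retron whose cation the peroxide can trap), and C2 and C7 are 1,4-cis on the 1,2-dioxane ring, so a C1–O–C10 ester tether can fix C6.
5. 13 comes from (S)-β-peroxy acid 11 (organocatalytic peroxidation of enal 9 sets C3) and dienol 5 (Negishi carboalumination sets the 8E olefin).

Key step: step 9

Remark: locants C1–C16 follow the plakortolide skeleton (C1 lactone carbonyl, C3 CH–O–O, C4 and C6 the quaternary carbons, C7–C16 the side chain); in step 5 the (S)-catalyst is assumed, from its usual facial shielding, to give the 3S product.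

**Step 1**
Reactants: 1 3-chloro-2-methylprop-1-ene; 2 ethynylmagnesium bromide
Product: 3 2-methylpent-1-en-4-yne
Conditions: CuCl (5 mol %), THF, 0 → 45 °C (2 in excess)
Reagents that add atoms: none
Why: Copper-catalysed coupling of an alkynyl Grignard reagent with an allylic chloride is a standard route to skipped enynes, and excess Grignard reagent suppresses double allylation.

**Step 2**
Reactants: 3 2-methylpent-1-en-4-yne
Product: 5 (2E)-3,5-dimethylhexa-2,5-dien-1-ol, via alkenylalane 4 (not isolated)
Conditions: Me3Al (2 equiv), Cp2ZrCl2 (0.2 equiv), CH2Cl2, 0 → 23 °C; then n-BuLi, THF, −78 °C; (CH2O)n, → 23 °C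
Reagents that add atoms: trimethylaluminium, C[Al](C)C; formaldehyde (from paraformaldehyde), C=O
Why: Negishi carboalumination adds Me–Al syn across the terminal alkyne with aluminium at the terminus, which fixes the E trisubstituted olefin, and the derived alanate is hydroxymethylated with retention while the 1,1-disubstituted alkene is not carbometalated.

**Step 3**
Reactants: 6 methyl 2,2-dimethoxypropanoate
Product: 7 2,2-dimethoxypropanal
Conditions: i-Bu2AlH (1.05 equiv), CH2Cl2, −78 °C
Reagents that add atoms: none
Why: Partial reduction of an α,α-dialkoxy ester with i-Bu2AlH stops at the chelate-stabilised tetrahedral aluminate at low temperature and releases the aldehyde on work-up.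

**Step 4**
Reactants: 7 2,2-dimethoxypropanal; 8 (triphenylphosphoranylidene)acetaldehyde
Product: 9 (2E)-4,4-dimethoxypent-2-enal
Conditions: CH2Cl2, 23 °C (8, 1.0 equiv)
Reagents that add atoms: none
Why: Wittig olefination with the stabilised formylmethylene ylide should give the E enal, and the stoichiometric amount of ylide limits a second homologation.

**Step 5**
Reactants: 9 (2E)-4,4-dimethoxypent-2-enal
Product: 10 (3S)-3-(tert-butylperoxy)-4,4-dimethoxypentanal
Conditions: (S)-2-{bis[3,5-bis(trifluoromethyl)phenyl](trimethylsilyloxy)methyl}pyrrolidine (10 mol %), PhCO2H (10 mol %), t-BuOOH (1.5 equiv, in decane), toluene, −20 °C; crude product used at once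
Reagents that add atoms: tert-butyl hydroperoxide, CC(C)(C)OO
Why: This is an iminium-catalysed enantioselective conjugate addition of a hydroperoxide to an enal (organocatalytic β-peroxidation), in which the aryl(silyloxy)methyl group of the catalyst shields one face of the E iminium so that the peroxide adds to C3 from the open face to give 3S, while acid co-catalyst and low temperature favour protonation of the enamine over its closure to the epoxide.

**Step 6**
Reactants: 10 (3S)-3-(tert-butylperoxy)-4,4-dimethoxypentanal
Product: 11 (3S)-3-(tert-butylperoxy)-4,4-dimethoxypentanoic acid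
Conditions: NaClO2, NaH2PO4, 2-methylbut-2-ene, t-BuOH/H2O, 0 °C
Reagents that add atoms: sodium chlorite, [Na+].[O-]Cl=O
Why: Pinnick oxidation converts the aldehyde to the acid without touching the dialkyl peroxide or, at 0 °C, the inductively deactivated ketal, and removes the elimination-prone β-peroxy aldehyde at once.

**Step 7**
Reactants: 11 (3S)-3-(tert-butylperoxy)-4,4-dimethoxypentanoic acid; 5 (2E)-3,5-dimethylhexa-2,5-dien-1-ol
Product: 12 (2E)-3,5-dimethylhexa-2,5-dien-1-yl (3S)-3-(tert-butylperoxy)-4,4-dimethoxypentanoate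
Conditions: EDC·HCl, DMAP (10 mol %), CH2Cl2, 0 °C
Reagents that add atoms: none
Why: Steglich-type carbodiimide esterification of a primary allylic alcohol runs at 0 °C with only catalytic DMAP, which should be mild enough to avoid β-elimination of the tert-butylperoxy group.

**Step 8**
Reactants: 12 (2E)-3,5-dimethylhexa-2,5-dien-1-yl (3S)-3-(tert-butylperoxy)-4,4-dimethoxypentanoate
Product: 13 (2E)-3,5-dimethylhexa-2,5-dien-1-yl (3S)-3-(tert-butylperoxy)-4-oxopentanoate
Conditions: PPTS (0.3 equiv), acetone/H2O (10:1), 45 °C
Reagents that add atoms: water, O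
Why: Mild acid-catalysed hydrolysis of the dimethyl ketal unmasks the methyl ketone, and PPTS is too weak an acid to protonate the 2-methylallyl unit or cleave the tert-butyl peroxide.

**Step 9**
Reactants: 13 (2E)-3,5-dimethylhexa-2,5-dien-1-yl (3S)-3-(tert-butylperoxy)-4-oxopentanoate
Product: 14 (1S,6E,9R,12S)-12-hydroxy-7,9,12-trimethyl-4,10,11-trioxabicyclo[7.2.2]tridec-6-en-3-one (plakortolide numbering 3S,4S,6R: a 4-hydroxy-4,6-dimethyl-1,2-dioxane whose C3 and C6 are bridged on one face by –CH2–C(=O)–O–CH2–CH=C(CH3)–CH2–)
Conditions: SnCl4 (1.2 equiv), 2,6-di-tert-butyl-4-methylpyridine (0.2 equiv), CH2Cl2 (0.002 M), −78 → −40 °C; then aq. NaHCO3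
Reagents that add atoms: none
Why: Proposed new method: SnCl4 binds the ketone oxygen and the proximal peroxide oxygen in a five-membered chelate, the CH2 terminus of the 1,1-disubstituted alkene adds to the activated C4 carbonyl in a reversible Prins-type step (11-endo closure of the temporary macrolactone), and the tertiary C6 cation is trapped by the distal peroxide oxygen in a six-membered chair-like closure with loss of the tert-butyl group as t-BuCl, so the C4–C5 and O–C6 bonds of the 1,2-dioxane form in one operation as a stepwise [4+2] annulation. The closest known reactions are the SnCl4-promoted annulation of peroxycarbenium ions with alkenes to 1,2-dioxolanes (a peroxide oxygen captures the alkene-derived cation), the dealkylative cyclisation of unsaturated tert-butyl peroxides onto mercurinium or halonium ions, chelation-controlled Lewis acid additions of π-nucleophiles to α-alkoxy ketones, and Prins macrocyclisations. C4 is set relative to C3 by the chelate (C5 enters anti to C2, which places C5 syn to the O–O bond and the new tertiary oxygen cis to C2) and, because the C–C step is reversible, also by the product-determining closure, in which the small C4–O rather than the C4–CH3 sits syn-axial to the tether arm. C6 is set by the tether: the seven-atom chain C2–C1(=O)–O–C10–C9=C8–C7 with its E olefin can bridge C3 and C6 of a six-membered ring only 1,4-cis, so C7 must lie on the face of C2 and the methyl group on the other face, which is the 6R configuration that an untethered cation would not favour. The step needs chemoselectivity for the 1,1-disubstituted over the trisubstituted alkene (the latter is deactivated by its allylic acyloxy group and could only close a seven-membered lactone through an s-cis ester) and capture of the cation before proton loss; high dilution, low temperature and the hindered pyridine base serve these needs.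

**Step 10**
Reactants: 14 (1S,6E,9R,12S)-12-hydroxy-7,9,12-trimethyl-4,10,11-trioxabicyclo[7.2.2]tridec-6-en-3-one
Product: 15 (1S,4R,6S)-4-[(2E)-4-hydroxy-2-methylbut-2-en-1-yl]-4,6-dimethyl-2,3,7-trioxabicyclo[4.3.0]nonan-8-one
Conditions: camphorsulfonic acid (10 mol %), CH2Cl2, 23 °C
Reagents that add atoms: none
Why: In this acid-catalysed translactonisation the tertiary C4 hydroxyl, held cis to the C2 arm, attacks the macrolactone carbonyl in a 5-exo-trig mode, so the 11-membered ring contracts to the γ-lactone and releases the allylic alcohol without touching a stereocentre.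

**Step 11**
Reactants: 15 (1S,4R,6S)-4-[(2E)-4-hydroxy-2-methylbut-2-en-1-yl]-4,6-dimethyl-2,3,7-trioxabicyclo[4.3.0]nonan-8-one
Product: 16 (1S,4R,6S)-4,6-dimethyl-4-[(2E)-2-methyl-4-oxobut-2-en-1-yl]-2,3,7-trioxabicyclo[4.3.0]nonan-8-one
Conditions: MnO2 (excess), CH2Cl2, 23 °C
Reagents that add atoms: none
Why: MnO2 oxidises the primary allylic alcohol selectively to the E enal under neutral conditions that should leave the dialkyl peroxide, the lactone and the olefin geometry intact.

**Step 12**
Reactants: 17 hex-5-en-1-ol; 18 styrene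
Product: 19 (5E)-6-phenylhex-5-en-1-ol
Conditions: second-generation Grubbs catalyst (2 mol %), 18 (3 equiv), CH2Cl2, 40 °C
Reagents that add atoms: none
Why: Olefin cross-metathesis of a terminal alkene with excess styrene should give the E β-alkylstyrene under thermodynamic control.

**Step 13**
Reactants: 19 (5E)-6-phenylhex-5-en-1-ol; 20 1-phenyl-1H-tetrazole-5-thiol
Product: 21 1-phenyl-5-{[(5E)-6-phenylhex-5-en-1-yl]sulfanyl}-1H-tetrazole
Conditions: PPh3, DIAD, THF, 0 → 23 °C
Reagents that add atoms: none
Why: Mitsunobu thioetherification of a primary alcohol with the acidic heteroaryl thiol is a reliable SN2 process.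

**Step 14**
Reactants: 21 1-phenyl-5-{[(5E)-6-phenylhex-5-en-1-yl]sulfanyl}-1H-tetrazole
Product: 22 1-phenyl-5-{[(5E)-6-phenylhex-5-en-1-yl]sulfonyl}-1H-tetrazole
Conditions: (NH4)6Mo7O24·4H2O (10 mol %), 30% aq. H2O2, EtOH, 0 → 23 °C
Reagents that add atoms: hydrogen peroxide, OO
Why: Molybdate-catalysed oxidation with H2O2 takes the sulfide to the sulfone faster than it epoxidises the styrenyl double bond.

**Step 15**
Reactants: 16 (1S,4R,6S)-4,6-dimethyl-4-[(2E)-2-methyl-4-oxobut-2-en-1-yl]-2,3,7-trioxabicyclo[4.3.0]nonan-8-one; 22 1-phenyl-5-{[(5E)-6-phenylhex-5-en-1-yl]sulfonyl}-1H-tetrazole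
Product: 23 plakortolide H, (1S,4R,6S)-4,6-dimethyl-4-[(2E,4E,9E)-2-methyl-10-phenyldeca-2,4,9-trien-1-yl]-2,3,7-trioxabicyclo[4.3.0]nonan-8-one
Conditions: 22, KN(SiMe3)2, DME, −78 °C; then 16, −78 → 0 °C
Reagents that add atoms: none
Why: In this Julia–Kocienski olefination the pre-metalated 1-phenyltetrazolyl sulfone adds to the enal and Smiles rearrangement–elimination should give the C10=C11 bond with the E selectivity typical of this sulfone, while pre-metalation keeps free base away from the lactone α-protons and the β-peroxy linkage.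

**Compound list**
1 | 3-chloro-2-methylprop-1-ene | C=C(C)CCl | starting material
2 | ethynylmagnesium bromide | C#C[Mg]Br | starting material
3 | 2-methylpent-1-en-4-yne | C=C(C)CC#C | intermediate
4 | [(1E)-2,4-dimethylpenta-1,4-dien-1-yl]dimethylalane | C=C(C)C/C(C)=C/[Al](C)C | intermediate
5 | (2E)-3,5-dimethylhexa-2,5-dien-1-ol | C=C(C)C/C(C)=C/CO | intermediate
6 | methyl 2,2-dimethoxypropanoate | COC(=O)C(C)(OC)OC | starting material
7 | 2,2-dimethoxypropanal | CC(OC)(OC)C=O | intermediate
8 | (triphenylphosphoranylidene)acetaldehyde | O=CC=P(c1ccccc1)(c1ccccc1)c1ccccc1 | starting material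
9 | (2E)-4,4-dimethoxypent-2-enal | CC(OC)(OC)/C=C/C=O | intermediate
10 | (3S)-3-(tert-butylperoxy)-4,4-dimethoxypentanal | CC(OC)(OC)[C@@H](OOC(C)(C)C)CC=O | intermediate
11 | (3S)-3-(tert-butylperoxy)-4,4-dimethoxypentanoic acid | CC(OC)(OC)[C@@H](OOC(C)(C)C)CC(=O)O | intermediate
12 | (2E)-3,5-dimethylhexa-2,5-dien-1-yl (3S)-3-(tert-butylperoxy)-4,4-dimethoxypentanoate | CC(OC)(OC)[C@@H](OOC(C)(C)C)CC(=O)OC/C=C(\C)CC(C)=C | intermediate
13 | (2E)-3,5-dimethylhexa-2,5-dien-1-yl (3S)-3-(tert-butylperoxy)-4-oxopentanoate | CC(=O)[C@@H](OOC(C)(C)C)CC(=O)OC/C=C(\C)CC(C)=C | intermediate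
14 | (1S,6E,9R,12S)-12-hydroxy-7,9,12-trimethyl-4,10,11-trioxabicyclo[7.2.2]tridec-6-en-3-one | C[C@]1(O)C[C@]2(C)OO[C@H]1CC(=O)OC/C=C(\C)C2 | intermediate
15 | (1S,4R,6S)-4-[(2E)-4-hydroxy-2-methylbut-2-en-1-yl]-4,6-dimethyl-2,3,7-trioxabicyclo[4.3.0]nonan-8-one | C/C(=C\CO)C[C@]1(C)C[C@]2(C)OC(=O)C[C@@H]2OO1 | intermediate
16 | (1S,4R,6S)-4,6-dimethyl-4-[(2E)-2-methyl-4-oxobut-2-en-1-yl]-2,3,7-trioxabicyclo[4.3.0]nonan-8-one | C/C(=C\C=O)C[C@]1(C)C[C@]2(C)OC(=O)C[C@@H]2OO1 | intermediate
17 | hex-5-en-1-ol | OCCCCC=C | starting material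
18 | styrene | C=Cc1ccccc1 | starting material
19 | (5E)-6-phenylhex-5-en-1-ol | OCCCC/C=C/c1ccccc1 | intermediate
20 | 1-phenyl-1H-tetrazole-5-thiol | Sc1nnnn1-c1ccccc1 | starting material
21 | 1-phenyl-5-{[(5E)-6-phenylhex-5-en-1-yl]sulfanyl}-1H-tetrazole | c1ccc(cc1)-n1nnnc1SCCCC/C=C/c1ccccc1 | intermediate
22 | 1-phenyl-5-{[(5E)-6-phenylhex-5-en-1-yl]sulfonyl}-1H-tetrazole | O=S(=O)(CCCC/C=C/c1ccccc1)c1nnnn1-c1ccccc1 | intermediate
23 | plakortolide H | C/C(=C\C=C\CCC/C=C/c1ccccc1)C[C@]1(C)C[C@]2(C)OC(=O)C[C@@H]2OO1 | target

**Totals**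
Total step count: 15.
Longest linear sequence: 10 steps (steps 3–11 and 15, from methyl 2,2-dimethoxypropanoate 6).

**Steps most likely to fail**

Step 9 (Proposed new method). The C6 cation may lose a proton (carbonyl-ene outcome) faster than the hindered tert-butyl peroxide oxygen captures it, or SnCl4 may ionise the tert-butyl peroxide during the slow macrocyclic C–C bond formation. The fallback makes the two bonds one after the other by known reactions and sets out from keto ester 13. A Me2AlCl-promoted intramolecular carbonyl-ene reaction at high dilution (CH2Cl2, −78 → 0 °C; the aluminium reagent is both chelating Lewis acid and proton scavenger) takes the proton-loss channel on purpose. It should give the 11-membered homoallylic alcohol (4S,5S,9E)-4-(tert-butylperoxy)-5-hydroxy-5,9-dimethyl-7-methylidene-1-oxacycloundec-9-en-2-one F1, and its endocyclic double-bond isomer converges in the next operation. Dealkylative cycloperoxymercuration with Hg(OAc)2 (CH2Cl2, 0 °C) lets the peroxide oxygen attack the mercurinium ion at the tertiary carbon with loss of the tert-butyl group. It closes the 1,2-dioxane, still under control of the ester bridge, to the organomercurial (1S,6E,9R,12S)-9-{[(acetyloxy)mercurio]methyl}-12-hydroxy-7,12-dimethyl-4,10,11-trioxabicyclo[7.2.2]tridec-6-en-3-one F2. Demercuration with NaBH4 in aq. NaOH at 0 °C turns CH2HgOAc into the C6 methyl group and comes back to the route at 14.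

Step 5. Slow iminium formation and addition at an enal flanked by a quaternary ketal carbon may let the β-peroxy enamine close to the epoxy aldehyde, or may erode enantiomeric purity through reversible addition. The fallback takes the peroxide stereocentre from the chiral pool and sets it by SN2 inversion; it sets out from dienol 5 and commercial (R)-2,2-dimethyl-5-oxo-1,3-dioxolane-4-acetic acid. Esterification (EDC·HCl, DMAP, CH2Cl2, 0 °C) should give (2E)-3,5-dimethylhexa-2,5-dien-1-yl [(4R)-2,2-dimethyl-5-oxo-1,3-dioxolan-4-yl]acetate F3. Aminolysis of the dioxolanone with N,O-dimethylhydroxylamine (THF, 23 °C) opens it to the Weinreb amide (2E)-3,5-dimethylhexa-2,5-dien-1-yl (3R)-3-hydroxy-4-[methoxy(methyl)amino]-4-oxobutanoate F4. Triflation (Tf2O, 2,6-lutidine, CH2Cl2, −78 °C) gives (2E)-3,5-dimethylhexa-2,5-dien-1-yl (3R)-4-[methoxy(methyl)amino]-4-oxo-3-{[(trifluoromethyl)sulfonyl]oxy}butanoate F5. Displacement with t-BuOOH and K2CO3 (inversion at the α-carbonyl carbon) gives (2E)-3,5-dimethylhexa-2,5-dien-1-yl (3S)-3-(tert-butylperoxy)-4-[methoxy(methyl)amino]-4-oxobutanoate F6. MeMgBr (THF, −78 °C, Weinreb ketone synthesis) then comes back to the route at 13, so steps 3–8 are bypassed.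

Step 8. The neighbouring peroxide slows ketal hydrolysis, so the acid strength and temperature needed may begin to isomerise the skipped diene or ionise the allylic ester. The fallback unmasks the ketone before the acid-sensitive dienol is attached and sets out from acid 11. Hydrolysis with CF3CO2H/H2O in CH2Cl2 at 0 °C should give (3S)-3-(tert-butylperoxy)-4-oxopentanoic acid F7. Mitsunobu esterification with dienol 5 (PPh3, DIAD, THF, 0 °C) needs no base, which protects the enolisable α-peroxy ketone, and alkylates the carboxylate oxygen; it comes back to the route at 13.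

**Further compounds**
F1 | step 9 | (4S,5S,9E)-4-(tert-butylperoxy)-5-hydroxy-5,9-dimethyl-7-methylidene-1-oxacycloundec-9-en-2-one | C[C@]1(O)CC(=C)C/C(C)=C/COC(=O)C[C@@H]1OOC(C)(C)C
F2 | step 9 | (1S,6E,9R,12S)-9-{[(acetyloxy)mercurio]methyl}-12-hydroxy-7,12-dimethyl-4,10,11-trioxabicyclo[7.2.2]tridec-6-en-3-one | C[C@]1(O)C[C@]2(C[Hg]OC(C)=O)OO[C@H]1CC(=O)OC/C=C(\C)C2
F3 | step 5 | (2E)-3,5-dimethylhexa-2,5-dien-1-yl [(4R)-2,2-dimethyl-5-oxo-1,3-dioxolan-4-yl]acetate | CC1(C)O[C@H](CC(=O)OC/C=C(\C)CC(C)=C)C(=O)O1
F4 | step 5 | (2E)-3,5-dimethylhexa-2,5-dien-1-yl (3R)-3-hydroxy-4-[methoxy(methyl)amino]-4-oxobutanoate | CON(C)C(=O)[C@H](O)CC(=O)OC/C=C(\C)CC(C)=C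
F5 | step 5 | (2E)-3,5-dimethylhexa-2,5-dien-1-yl (3R)-4-[methoxy(methyl)amino]-4-oxo-3-{[(trifluoromethyl)sulfonyl]oxy}butanoate | CON(C)C(=O)[C@H](OS(=O)(=O)C(F)(F)F)CC(=O)OC/C=C(\C)CC(C)=C
F6 | step 5 | (2E)-3,5-dimethylhexa-2,5-dien-1-yl (3S)-3-(tert-butylperoxy)-4-[methoxy(methyl)amino]-4-oxobutanoate | CON(C)C(=O)[C@@H](OOC(C)(C)C)CC(=O)OC/C=C(\C)CC(C)=C
F7 | step 8 | (3S)-3-(tert-butylperoxy)-4-oxopentanoic acid | CC(=O)[C@@H](OOC(C)(C)C)CC(=O)O
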